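The C4 methylene of the heptane chain, flanked by the C3 and C5 carbinol carbons, is read as the opened form of an oxirane ring across C4–C5 next to a free C3 hydroxyl. The two 4-hydroxyphenyl rings are carried as benzyl ethers. A Sharpless epoxidation run as a kinetic resolution on racemic (E)-1,7-bis[4-(benzyloxy)phenyl]hept-4-en-3-ol should close that oxirane, form both C–O bonds and fix C3, C4 and C5 as the erythro (3R,4R,5R) epoxy alcohol in one operation. Hydroxyl-directed hydride opening at C4, monoacetylation of the twofold-symmetric anti-diol and hydrogenolysis follow. The E-pure precursor comes from cross-metathesis of a vinyl carbinol with a 4-aryl-1-butene.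

Key step: step 6

Remark on the chemistry: locants C1–C7 refer to the heptane chain. Because the (3R,5R)-diol 11 has a twofold axis, its two hydroxyls are homotopic, so acetylation of either one gives the target and no hydroxyl differentiation is needed.

Step 1
Reactants: 1 3-(4-hydroxyphenyl)propan-1-ol
Product: 2 3-[4-(benzyloxy)phenyl]propan-1-ol
Conditions: BnBr, K2CO3, acetone, reflux
Reagents that add atoms: benzyl bromide, BrCc1ccccc1
Why: Williamson etherification; K2CO3 deprotonates only the phenol, so the phenoxide is benzylated and the aliphatic hydroxyl stays free.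

Step 2
Reactants: 2 3-[4-(benzyloxy)phenyl]propan-1-ol
Product: 3 3-[4-(benzyloxy)phenyl]propanal
Conditions: TEMPO (cat.), PhI(OAc)2, CH2Cl2, rt
Reagents that add atoms: none
Why: TEMPO-catalysed oxoammonium oxidation with PhI(OAc)2 as terminal oxidant should stop at the aldehyde in CH2Cl2 and leave the benzyl aryl ether untouched.

Step 3
Reactants: 3 3-[4-(benzyloxy)phenyl]propanal; 4 vinylmagnesium bromide
Product: 5 rac-5-[4-(benzyloxy)phenyl]pent-1-en-3-ol
Conditions: THF, −78 to 0 °C; then aq. NH4Cl
Reagents that add atoms: none
Why: Grignard 1,2-addition to an unhindered aldehyde at low temperature should outrun enolisation; the carbinol centre is deliberately left racemic because step 6 resolves it.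

Step 4
Reactants: 6 4-(benzyloxy)benzyl chloride; 7 allylmagnesium bromide
Product: 8 4-[4-(benzyloxy)phenyl]but-1-ene
Conditions: THF, 0 °C to rt; then aq. NH4Cl
Reagents that add atoms: none
Why: Grignard alkylation of a reactive benzylic chloride; allylmagnesium halides displace such chlorides directly, and the para benzyloxy group activates the chloride without interfering.

Step 5
Reactants: 5 rac-5-[4-(benzyloxy)phenyl]pent-1-en-3-ol; 8 4-[4-(benzyloxy)phenyl]but-1-ene (excess)
Product: 9 rac-(E)-1,7-bis[4-(benzyloxy)phenyl]hept-4-en-3-ol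
Conditions: second-generation Grubbs catalyst RuCl2(=CHPh)(PCy3)(H2IMes) (5 mol %), 1,4-benzoquinone (10 mol %), CH2Cl2, 40 °C
Reagents that add atoms: none
Why: Olefin cross-metathesis between a slowly dimerising secondary allylic alcohol and an excess of a rapidly dimerising terminal alkene should favour the E cross-product under thermodynamic control, driven by loss of ethene, with benzoquinone suppressing alkene isomerisation; residual Z isomer, which the resolution would handle poorly, is removed by chromatography.

Step 6
Reactants: 9 rac-(E)-1,7-bis[4-(benzyloxy)phenyl]hept-4-en-3-ol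
Product: 10 (3R,4R,5R)-4,5-epoxy-1,7-bis[4-(benzyloxy)phenyl]heptan-3-ol
Conditions: Ti(OiPr)4 (15 mol %), D-(−)-diisopropyl tartrate (18 mol %), anhydrous TBHP (0.45 equiv), 4 Å molecular sieves, CH2Cl2, −20 °C
Reagents that add atoms: tert-butyl hydroperoxide, CC(C)(C)OO
Why: The C3 alkoxide of 9 and tert-butyl peroxide bind to the dimeric titanium tartrate, and the peroxide oxygen is passed to the C4=C5 π bond in a concerted [2+1] oxygen-atom transfer; the closest known reaction type is the Sharpless asymmetric epoxidation applied as a kinetic resolution to a racemic secondary (E)-allylic alcohol. The oxirane ring (O, C4, C5) closes in that one suprafacial addition, both C–O bonds forming on the same alkene face, so the E geometry is carried into the trans epoxide. C4 and C5 are set by the D-(−)-tartrate, which fixes the alkene face that receives oxygen. C3 is selected, not made: only the (3R) alcohol can bind with its carbinol hydrogen instead of its arylethyl chain turned toward the tartrate ester groups, and this matched pairing leads to the erythro (3R,4R,5R) isomer. The step needs discrimination between the enantiomers and erythro selectivity; both are secured by the substrate being an (E)-1,2-disubstituted alkene with a free secondary hydroxyl at C3 and no substituent cis to the carbinol carbon, while keeping TBHP below half an equivalent leaves the (3S) alcohol unreacted. The benzyl aryl ethers offer no site for the oxidant.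

Step 7
Reactants: 10 (3R,4R,5R)-4,5-epoxy-1,7-bis[4-(benzyloxy)phenyl]heptan-3-ol
Product: 11 (3R,5R)-1,7-bis[4-(benzyloxy)phenyl]heptane-3,5-diol
Conditions: NaAlH2(OCH2CH2OCH3)2, THF, 0 °C to rt; then aq. KNaC4H4O6
Reagents that add atoms: none
Why: Hydroxyl-directed reductive opening of a 2,3-epoxy alcohol; the C3 alkoxyaluminate delivers hydride intramolecularly to the proximal carbon C4 and breaks only the C4–O bond, so the C3–O and C5–O bonds keep their configuration and the erythro epoxy alcohol should map onto the anti (3R,5R)-diol.

Step 8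
Reactants: 11 (3R,5R)-1,7-bis[4-(benzyloxy)phenyl]heptane-3,5-diol
Product: 13 (3R,5R)-1,7-bis[4-(benzyloxy)phenyl]-5-hydroxyheptan-3-yl acetate, via cyclic methyl orthoacetate 12 (not isolated)
Conditions: MeC(OMe)3, PPTS (cat.), CH2Cl2, rt; then 80% aq. AcOH, rt
Reagents that add atoms: trimethyl orthoacetate, CC(OC)(OC)OC; water, O
Why: Orthoester-mediated monoacylation of a diol; acid-catalysed exchange gives the six-membered cyclic orthoacetate, whose hydrolysis through the dioxanylium ion can release only a monoacetate, and either ring-opening direction gives the same compound without breaking a C–O bond at C3 or C5.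

Step 9
Reactants: 13 (3R,5R)-1,7-bis[4-(benzyloxy)phenyl]-5-hydroxyheptan-3-yl acetate
Product: 14 (3R,5R)-5-hydroxy-1,7-bis(4-hydroxyphenyl)heptan-3-yl acetate
Conditions: H2 (1 atm), 10% Pd/C, EtOAc, rt
Reagents that add atoms: none
Why: Heterogeneous hydrogenolysis of the two benzyl aryl ethers in a neutral aprotic solvent should free both phenols while the non-benzylic secondary acetate and alcohol are inert; a 1,3-acetyl shift would be degenerate in this twofold-symmetric framework.

Compound list
1 | 3-(4-hydroxyphenyl)propan-1-ol | OCCCc1ccc(O)cc1 | starting material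
2 | 3-[4-(benzyloxy)phenyl]propan-1-ol | OCCCc1ccc(OCc2ccccc2)cc1 | intermediate
3 | 3-[4-(benzyloxy)phenyl]propanal | O=CCCc1ccc(OCc2ccccc2)cc1 | intermediate
4 | vinylmagnesium bromide | C=C[Mg]Br | starting material
5 | rac-5-[4-(benzyloxy)phenyl]pent-1-en-3-ol | C=CC(O)CCc1ccc(OCc2ccccc2)cc1 | intermediate
6 | 4-(benzyloxy)benzyl chloride | ClCc1ccc(OCc2ccccc2)cc1 | starting material
7 | allylmagnesium bromide | C=CC[Mg]Br | starting material
8 | 4-[4-(benzyloxy)phenyl]but-1-ene | C=CCCc1ccc(OCc2ccccc2)cc1 | intermediate
9 | rac-(E)-1,7-bis[4-(benzyloxy)phenyl]hept-4-en-3-ol | OC(CCc1ccc(OCc2ccccc2)cc1)/C=C/CCc1ccc(OCc2ccccc2)cc1 | intermediate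
10 | (3R,4R,5R)-4,5-epoxy-1,7-bis[4-(benzyloxy)phenyl]heptan-3-ol (trans oxirane, erythro to the C3 hydroxyl) | O[C@H](CCc1ccc(OCc2ccccc2)cc1)[C@H]1O[C@@H]1CCc1ccc(OCc2ccccc2)cc1 | intermediate
11 | (3R,5R)-1,7-bis[4-(benzyloxy)phenyl]heptane-3,5-diol (anti) | O[C@H](CCc1ccc(OCc2ccccc2)cc1)C[C@H](O)CCc1ccc(OCc2ccccc2)cc1 | intermediate
12 | (4R,6R)-4,6-bis{2-[4-(benzyloxy)phenyl]ethyl}-2-methoxy-2-methyl-1,3-dioxane | COC1(C)O[C@H](CCc2ccc(OCc3ccccc3)cc2)C[C@@H](CCc2ccc(OCc3ccccc3)cc2)O1 | intermediate (not isolated)
13 | (3R,5R)-1,7-bis[4-(benzyloxy)phenyl]-5-hydroxyheptan-3-yl acetate | CC(=O)O[C@H](CCc1ccc(OCc2ccccc2)cc1)C[C@H](O)CCc1ccc(OCc2ccccc2)cc1 | intermediate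
14 | (3R,5R)-5-hydroxy-1,7-bis(4-hydroxyphenyl)heptan-3-yl acetate | CC(=O)O[C@H](CCc1ccc(O)cc1)C[C@H](O)CCc1ccc(O)cc1 | target

Total step count: 9.
Longest linear sequence: 8 steps (steps 1, 2, 3, 5, 6, 7, 8, 9); step 4 is a one-step side branch.

Steps most likely to fail

Step 6. The rate difference between the two enantiomers of 9 may prove too small, or the oxidation may run past half conversion. Either would lower the enantiomeric and diastereomeric purity of 10, and at best half of the material is lost. The fallback sets out from 9 (the recovered (3S) alcohol can enter at the same point) and comes back at 10. Oxidation with MnO2 in CH2Cl2 should give (E)-1,7-bis[4-(benzyloxy)phenyl]hept-4-en-3-one F1. Corey–Bakshi–Shibata reduction of F1 with (S)-2-methyl-CBS-oxazaborolidine and BH3·SMe2 in THF at low temperature, the alkenyl group acting as the larger carbonyl substituent, should give (3R,4E)-1,7-bis[4-(benzyloxy)phenyl]hept-4-en-3-ol F2. Epoxidation of F2 with Ti(OiPr)4, D-(−)-diisopropyl tartrate and TBHP, now run to full conversion as a reagent-matched diastereoselective reaction, should give 10. C3 then comes from the ketone reduction instead of from resolution.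

Step 5. The cross-metathesis may give an E/Z mixture, homodimerisation of 8 may outcompete the cross-coupling, or ruthenium hydride species may isomerise the allylic alcohol to the saturated ketone. The fallback sets out from 3 and comes back at 9. Ohira–Bestmann homologation of 3 (dimethyl (1-diazo-2-oxopropyl)phosphonate, K2CO3, MeOH) should give 4-[4-(benzyloxy)phenyl]but-1-yne F3. Deprotonation of F3 with n-butyllithium in THF at −78 °C and addition to a second portion of 3 should give rac-1,7-bis[4-(benzyloxy)phenyl]hept-4-yn-3-ol F4. Trans-hydroalumination of this propargylic alcohol with LiAlH4 in THF, followed by aqueous work-up, should give 9 as the E isomer only, since the geometry is then fixed by the anti addition through the cyclic alkoxyaluminate and not by equilibration.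

Step 7. Regiocontrol may be lost, with hydride delivered to C5 to give the 3,4-diol, or the opening of the secondary alkoxide complex may be sluggish. The fallback sets out from 10 and comes back at 11. Dess–Martin periodinane with NaHCO3 in CH2Cl2 should give (4S,5R)-4,5-epoxy-1,7-bis[4-(benzyloxy)phenyl]heptan-3-one F5. Treatment of F5 with SmI2 in THF/MeOH at −90 °C forms the ketyl, which can cleave only the adjacent C4–O bond, and should give (5R)-1,7-bis[4-(benzyloxy)phenyl]-5-hydroxyheptan-3-one F6 with C5 untouched. Evans–Saksena reduction of F6 with Me4NBH(OAc)3 in MeCN/AcOH at −20 °C delivers hydride intramolecularly from the C5-bound boron and should set C3 anti to C5, giving 11.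

Further compounds
F1 | step 6 | (E)-1,7-bis[4-(benzyloxy)phenyl]hept-4-en-3-one | O=C(CCc1ccc(OCc2ccccc2)cc1)/C=C/CCc1ccc(OCc2ccccc2)cc1
F2 | step 6 | (3R,4E)-1,7-bis[4-(benzyloxy)phenyl]hept-4-en-3-ol | O[C@H](CCc1ccc(OCc2ccccc2)cc1)/C=C/CCc1ccc(OCc2ccccc2)cc1
F3 | step 5 | 4-[4-(benzyloxy)phenyl]but-1-yne | C#CCCc1ccc(OCc2ccccc2)cc1
F4 | step 5 | rac-1,7-bis[4-(benzyloxy)phenyl]hept-4-yn-3-ol | OC(CCc1ccc(OCc2ccccc2)cc1)C#CCCc1ccc(OCc2ccccc2)cc1
F5 | step 7 | (4S,5R)-4,5-epoxy-1,7-bis[4-(benzyloxy)phenyl]heptan-3-one | O=C(CCc1ccc(OCc2ccccc2)cc1)[C@H]1O[C@@H]1CCc1ccc(OCc2ccccc2)cc1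
F6 | step 7 | (5R)-1,7-bis[4-(benzyloxy)phenyl]-5-hydroxyheptan-3-one | O=C(CCc1ccc(OCc2ccccc2)cc1)C[C@H](O)CCc1ccc(OCc2ccccc2)cc1
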